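The cis-decalin (eremophilane numbering) is unzipped at two bonds, C6–C7 of ring B and C5–C10 of ring A, to an acyclic (Z)-β-iodo dienone. One palladium(0) domino Heck reaction closes both rings. The C10 vinylpalladium adds 6-exo to the C5=C6 isopropenyl alkene and builds quaternary C5. The neopentyl C6–Pd so formed has no β-hydrogen and adds 6-exo to C7 of the prenyl enone, closing ring B. β-Hydride loss from a C11 methyl releases the isopropenyl group. The step exploits quaternary C5, flanked by C6 and C10, and the C7-isopropenyl C8 ketone. An Evans aldol sets C3/C4; C5, C7, C10 and C9 are relayed from them.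

Key step: step 9

Remark: C1–C10 is the decalin, C5 is quaternary, C14 is the 5-CH3, C15 is the 4-CH3, and C11–C13 is the isopropenyl group. α/β refer to the usual drawing with C14 and C15 β. Phosphine ligands on palladium are omitted in the SMILES of 15.

Step 1
Reactants: 1 pent-4-yn-1-ol
Product: 2 pent-4-ynal
Conditions: TEMPO (10 mol %), PhI(OAc)2, CH2Cl2, rt
Reagents that add atoms: none
Why: Oxoammonium-mediated (TEMPO) oxidation stops at the aldehyde and leaves the terminal alkyne untouched; no stereocentre is involved.

Step 2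
Reactants: 2 pent-4-ynal; 3 (S)-4-benzyl-3-propanoyl-1,3-oxazolidin-2-one
Product: 5 (S)-4-benzyl-3-[(2S,3R)-3-hydroxy-2-methylhept-6-ynoyl]-1,3-oxazolidin-2-one, via dibutylboron Z-enolate 4 (not isolated)
Conditions: 3, Bu2BOTf, Et3N, CH2Cl2, −78 → 0 °C; 2, −78 → 0 °C; pH 7 buffer, MeOH, H2O2, 0 °C
Reagents that add atoms: none
Why: Evans syn-aldol reaction: Z-boron enolate 4 reacts through a closed chair (Zimmerman–Traxler) transition state on the face away from the benzyl group, which sets C3 and C4 in the syn relationship that becomes the trans-diequatorial 3-O/4-CH3 pair of ring A.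

Step 3
Reactants: 5 aldol adduct
Product: 6 (2S,3R)-3-hydroxy-N-methoxy-N,2-dimethylhept-6-ynamide
Conditions: MeONHMe·HCl, AlMe3, CH2Cl2, −20 °C → rt; Rochelle salt work-up
Reagents that add atoms: N,O-dimethylhydroxylamine hydrochloride, CNOC.Cl
Why: Aluminium-amide transamidation, assisted by the free β-hydroxyl group, exchanges the auxiliary for the N-methoxy-N-methylamide (Weinreb amide) without touching C3 or C4.

Step 4
Reactants: 6 hydroxy Weinreb amide
Product: 7 (2S,3R)-3-(tert-butyldimethylsilyloxy)-N-methoxy-N,2-dimethylhept-6-ynamide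
Conditions: TBSOTf, 2,6-lutidine, CH2Cl2, −78 → 0 °C
Reagents that add atoms: tert-butyldimethylsilyl triflate, CC(C)(C)[Si](C)(C)OS(=O)(=O)C(F)(F)F
Why: Silylation of the secondary alcohol with the silyl triflate and a hindered base protects O3 for the organometallic, acidic and palladium steps that follow.

Step 5
Reactants: 7 silylated Weinreb amide
Product: 8 (3S,4R)-4-(tert-butyldimethylsilyloxy)-3-methyloct-7-yn-2-one
Conditions: MeMgBr (3 equiv), THF, −20 → 0 °C; aqueous work-up
Reagents that add atoms: methylmagnesium bromide, C[Mg]Br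
Why: Grignard addition to the Weinreb amide stops at the chelated tetrahedral adduct and gives the methyl ketone (C5, C14) on work-up; the extra equivalent only deprotonates the alkyne C–H, which is restored on work-up.

Step 6
Reactants: 8 methyl ketone
Product: 9 tert-butyl{[(3R,4R)-2,3-dimethyloct-1-en-7-yn-4-yl]oxy}dimethylsilane
Conditions: Ph3PCH3Br, KHMDS, THF, 0 °C; then 8, 0 °C → rt
Reagents that add atoms: methyltriphenylphosphonium bromide, C[P+](c1ccccc1)(c1ccccc1)c1ccccc1.[Br-]
Why: Wittig methylenation with the non-stabilised ylide at low temperature converts the C5 ketone into the C5=C6 1,1-disubstituted alkene faster than the α-stereocentre C4 epimerises.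

Step 7
Reactants: 9 enyne silyl ether; 10 3-methylbut-2-enoyl chloride
Product: 13 (9R,10R)-9-(tert-butyldimethylsilyloxy)-2,10,11-trimethyldodeca-2,11-dien-5-yn-4-one, via lithium acetylide 11 (not isolated), via alkynylzinc chloride 12 (not isolated)
Conditions: n-BuLi, THF, −78 °C; ZnCl2, −78 → 0 °C; 10, Pd(PPh3)4 (5 mol %), 0 °C → rt
Reagents that add atoms: none
Why: Palladium-catalysed acylation of an alkynylzinc halide with an acid chloride (Negishi-type ketone synthesis) gives the cross-conjugated enynone without over-addition and without an amine base that would deconjugate the senecioyl unit.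

Step 8
Reactants: 13 enynone
Product: 14 (5Z,9R,10R)-9-(tert-butyldimethylsilyloxy)-6-iodo-2,10,11-trimethyldodeca-2,5,11-trien-4-one
Conditions: LiI, AcOH, MeCN, rt
Reagents that add atoms: lithium iodide, [Li+].[I-]
Why: Conjugate hydroiodination of the ynone: iodide adds to the alkynyl β-carbon C10 and the allenolate is protonated anti, which should give the Z-β-iodo enone with iodine cis to the C8 carbonyl, while the β,β-disubstituted enone and the isolated alkene do not react.

Step 9
Reactants: 14 (Z)-β-iodo dienone
Product: 16 3-O-TBS-petasol [3α-(tert-butyldimethylsilyloxy)-7α-isopropenyl-eremophila-9,11-dien-8-one; (3R,4R,5R,7S)], via σ-alkylpalladium species 15 (not isolated)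
Conditions: Pd(OAc)2 (10 mol %), PPh3 (25 mol %), Ag2CO3 (1.5 equiv), THF (0.01 M), 65 °C
Reagents that add atoms: none
Why: Oxidative addition of Pd(0) into the C10–I bond occurs with retention, so palladium stays cis to the C8 acyl group, and after iodide abstraction by silver a syn 6-exo-trig carbopalladation of C5=C6 forms C5–C10 (ring A) and gives 15, in which C6–Pd is neopentyl and cannot undergo β-hydride elimination; a second syn 6-exo-trig insertion into C7=C11 forms C6–C7 (ring B), and syn β-hydride elimination from a C11 methyl releases the isopropenyl group and Pd–H, which silver carbonate returns to Pd(0). The closest known reaction type is the domino intramolecular Heck cyclisation of vinyl halides with 1,1-disubstituted alkenes through neopentyl σ-alkylpalladium intermediates, combined with the familiar exo Heck closure onto the α-carbon of β,β-disubstituted acryloyl (prenyl-type) units. C5 is set in the first insertion by a chair-like transition state with C3–OTBS and C4–CH3 equatorial, the =CH2 terminus pseudo-equatorial and eclipsed with C10–Pd, and the C14 methyl pseudo-axial, which makes C14 cis to C15. C7 is set in the second insertion, in which the enone reacts in its preferred s-cis form and C11–Pd takes the pseudo-equatorial position anti to the axial C14 methyl, so the 7α-isopropenyl epimer should form; this centre is inverted in step 10. The step needs the Z geometry of 14 (secured by the anti hydroiodination), exo over endo closure (secured by the tether lengths), and 6-exo capture of 15 in preference to 3-exo closure onto C9=C10, which is reversible and has no β-hydrogen exit. Any isopropylidene isomer from β-hydride loss at C7–H converges with 16 on trienolate 17 in the next step.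

Step 10
Reactants: 16 3-O-TBS-petasol
Product: 18 3-O-TBS-neopetasol [7β-isopropenyl epimer of 16; (3R,4R,5R,7R)], via potassium trienolate 17 (not isolated)
Conditions: KHMDS (1.1 equiv), THF, −78 °C; then AcOH (5 equiv) in THF, −78 °C; neutral work-up
Reagents that add atoms: none
Why: Kinetic α′-deprotonation gives the flat cross-conjugated trienolate 17, and kinetic α-protonation of this extended enolate (deconjugative protonation) should occur at C7 on the α-face, anti to the axial C14 methyl that is 1,3 to C7, which places the isopropenyl group β.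

Step 11
Reactants: 18 3-O-TBS-neopetasol
Product: 20 9β-(dimethylphenylsilyloxy)-3α-(tert-butyldimethylsilyloxy)-7β-isopropenyl-10βH-eremophil-11-en-8-one, via silyl enol ether 19 (not isolated)
Conditions: [(Ph3P)CuH]6 (5 mol %), PhMe2SiH (1.5 equiv), toluene, rt; filter through Florisil, concentrate; mCPBA (1.05 equiv), NaHCO3, CH2Cl2, −20 °C
Reagents that add atoms: dimethylphenylsilane, C[SiH](C)c1ccccc1; 3-chloroperbenzoic acid, O=C(OO)c1cccc(Cl)c1
Why: Copper hydride 1,4-hydrosilylation followed by Rubottom oxidation: the 7β-isopropenyl group holds ring B in the inverted half-chair, so axial hydride attack at C10 comes from the β-face and gives the cis-fused, regiodefined C8=C9 silyl enol ether 19, whose convex β-face is epoxidised faster than the 1,1-disubstituted alkene, and 1,4-silyl migration leaves the equatorial 9β-silyloxy ketone.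

Step 12
Reactants: 20 bis-silyl ether
Product: 21 3α,9β-dihydroxy-7β-isopropenyl-10βH-eremophil-11-en-8-one [(3R,4R,5R,7R,9R,10S)]
Conditions: HF·pyridine, pyridine, THF, 0 °C → rt
Reagents that add atoms: none
Why: Fluoride-mediated cleavage of both silyl ethers under buffered, mildly acidic conditions avoids enolate formation, so C7 and C9 (both already equatorial) and the β,γ-position of the alkene are preserved.

Step 13
Reactants: 21 diol; 22 angelic acid [(Z)-2-methylbut-2-enoic acid]
Product: 24 3α,9β-bis(angeloyloxy)-7β-isopropenyl-10βH-eremophil-11-en-8-one [(3R,4R,5R,7R,9R,10S); CNP0174755.1], via mixed anhydride 23 (not isolated)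
Conditions: 22 (4 equiv), 2,4,6-trichlorobenzoyl chloride, Et3N, toluene, rt, filter; then 21, toluene, 75 °C
Reagents that add atoms: none
Why: Acylation by the preformed mixed anhydride (Yamaguchi-type activation without nucleophilic catalyst or free base) transfers the less hindered angeloyl group to both equatorial secondary alcohols and avoids Z→E isomerisation of the angelate and enolisation at C7; no stereocentre is touched.

Compound list
1 | pent-4-yn-1-ol | C#CCCCO | starting material
2 | pent-4-ynal | C#CCCC=O | intermediate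
3 | (S)-4-benzyl-3-propanoyl-1,3-oxazolidin-2-one | CCC(=O)N1C(=O)OC[C@@H]1Cc1ccccc1 | starting material
4 | dibutylboron (Z)-enolate of 3 | C/C=C(\OB(CCCC)CCCC)N1C(=O)OC[C@@H]1Cc1ccccc1 | intermediate
5 | (S)-4-benzyl-3-[(2S,3R)-3-hydroxy-2-methylhept-6-ynoyl]-1,3-oxazolidin-2-one | C#CCC[C@@H](O)[C@@H](C(=O)N1C(=O)OC[C@@H]1Cc1ccccc1)C | intermediate
6 | (2S,3R)-3-hydroxy-N-methoxy-N,2-dimethylhept-6-ynamide | C#CCC[C@@H](O)[C@@H](C(=O)N(C)OC)C | intermediate
7 | (2S,3R)-3-(tert-butyldimethylsilyloxy)-N-methoxy-N,2-dimethylhept-6-ynamide | C#CCC[C@@H](O[Si](C)(C)C(C)(C)C)[C@@H](C(=O)N(C)OC)C | intermediate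
8 | (3S,4R)-4-(tert-butyldimethylsilyloxy)-3-methyloct-7-yn-2-one | C#CCC[C@@H](O[Si](C)(C)C(C)(C)C)[C@@H](C(C)=O)C | intermediate
9 | tert-butyl{[(3R,4R)-2,3-dimethyloct-1-en-7-yn-4-yl]oxy}dimethylsilane | C#CCC[C@@H](O[Si](C)(C)C(C)(C)C)[C@@H](C(C)=C)C | intermediate
10 | 3-methylbut-2-enoyl chloride | CC(C)=CC(=O)Cl | starting material
11 | lithium acetylide of 9 | [Li]C#CCC[C@@H](O[Si](C)(C)C(C)(C)C)[C@@H](C(C)=C)C | intermediate
12 | alkynylzinc chloride of 9 | Cl[Zn]C#CCC[C@@H](O[Si](C)(C)C(C)(C)C)[C@@H](C(C)=C)C | intermediate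
13 | (9R,10R)-9-(tert-butyldimethylsilyloxy)-2,10,11-trimethyldodeca-2,11-dien-5-yn-4-one | CC(C)=CC(=O)C#CCC[C@@H](O[Si](C)(C)C(C)(C)C)[C@@H](C(C)=C)C | intermediate
14 | (5Z,9R,10R)-9-(tert-butyldimethylsilyloxy)-6-iodo-2,10,11-trimethyldodeca-2,5,11-trien-4-one | CC(C)=CC(=O)/C=C(\I)CC[C@@H](O[Si](C)(C)C(C)(C)C)[C@@H](C(C)=C)C | intermediate
15 | monocyclic neopentyl σ-alkylpalladium(II) cation (ring A closed, C6–Pd, exocyclic (Z)-C9=C10 dienone, phosphines omitted) | CC(C)=CC(=O)/C=C1/CC[C@@H](O[Si](C)(C)C(C)(C)C)[C@H](C)[C@@]1(C)C[Pd+] | intermediate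
16 | 3-O-TBS-petasol, (3R,4R,5R,7S)-3-(tert-butyldimethylsilyloxy)eremophila-9,11-dien-8-one | C=C(C)[C@@H]1C[C@@]2(C)C(CC[C@@H](O[Si](C)(C)C(C)(C)C)[C@@H]2C)=CC1=O | intermediate
17 | potassium 8-oxido-eremophila-7,9,11-triene (trienolate of 16) | C=C(C)C1=C([O-])C=C2CC[C@@H](O[Si](C)(C)C(C)(C)C)[C@H](C)[C@@]2(C)C1.[K+] | intermediate
18 | 3-O-TBS-neopetasol, (3R,4R,5R,7R)-3-(tert-butyldimethylsilyloxy)eremophila-9,11-dien-8-one | C=C(C)[C@H]1C[C@@]2(C)C(CC[C@@H](O[Si](C)(C)C(C)(C)C)[C@@H]2C)=CC1=O | intermediate
19 | cis-fused 8-(dimethylphenylsilyloxy)-3α-(tert-butyldimethylsilyloxy)-7β-isopropenyl-10βH-eremophila-8,11-diene | C=C(C)[C@H]1C[C@@]2(C)[C@H](CC[C@@H](O[Si](C)(C)C(C)(C)C)[C@@H]2C)C=C1O[Si](C)(C)c3ccccc3 | intermediate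
20 | 9β-(dimethylphenylsilyloxy)-3α-(tert-butyldimethylsilyloxy)-7β-isopropenyl-10βH-eremophil-11-en-8-one | C=C(C)[C@H]1C[C@@]2(C)[C@H](CC[C@@H](O[Si](C)(C)C(C)(C)C)[C@@H]2C)[C@@H](O[Si](C)(C)c3ccccc3)C1=O | intermediate
21 | 3α,9β-dihydroxy-7β-isopropenyl-10βH-eremophil-11-en-8-one | C=C(C)[C@H]1C[C@@]2(C)[C@H](CC[C@@H](O)[C@@H]2C)[C@@H](O)C1=O | intermediate
22 | angelic acid, (Z)-2-methylbut-2-enoic acid | C/C=C(/C)C(=O)O | starting material
23 | angelic 2,4,6-trichlorobenzoic anhydride | C/C=C(/C)C(=O)OC(=O)c1c(Cl)cc(Cl)cc1Cl | intermediate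
24 | 3α,9β-bis(angeloyloxy)-7β-isopropenyl-10βH-eremophil-11-en-8-one, (3R,4R,5R,7R,9R,10S), CNP0174755.1 | C=C(C)[C@H]1C[C@@]2(C)[C@H](CC[C@@H](OC(=O)/C(C)=C\C)[C@@H]2C)[C@@H](OC(=O)/C(C)=C\C)C1=O | target

Total step count: 13. Longest linear sequence: 13 steps (from 1).

Steps most likely to fail

Step 9. The neopentyl palladium species may be diverted by 3-exo closure onto C9=C10. Insertion into the trisubstituted, electron-poor C7=C11 alkene may be too slow. The vinylpalladium may lose its Z geometry, and facial selectivity at C5 may be poor. The fallback sets out from 14 and splits the cascade into an atom-transfer cyclisation and an anionic ring closure. Pd(0) with a very bulky phosphine (carboiodination, with C(sp3)–I reductive elimination after the first 6-exo insertion) should give the monocyclic neopentyl iodide F1. Treatment of F1 with KHMDS in THF removes a γ-proton of the prenyl enone. The extended enolate then alkylates at its α-carbon C7 with the CH2I group in a 6-(enolendo)-exo-tet closure. This forms the same C6–C7 bond and comes back to the route at 16; any C7 mixture is levelled in step 10.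

Step 11. Hydride may be delivered to the α-face of C10, giving a trans ring fusion. The silyl trapping may be incomplete, or the isopropenyl group may be epoxidised in competition. The fallback sets out from 18 and replaces the closed-shell hydride/peracid sequence by a radical reductive α-oxygenation. Mn(dpm)3 (cat.), PhSiH3 and O2 in i-PrOH (Mukaiyama-type hydrogen-atom transfer to C10, with O2 capture at C9) should give the 9β-hydroperoxy ketone F4. P(OEt)3 reduces F4 to the 9β-hydroxy ketone F5. HF·pyridine then removes the C3 silyl group and the sequence comes back at 21.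

Step 10. Protonation of the trienolate may show poor facial selectivity or occur at the γ-carbon C12, and the kinetic epimer may revert on isolation. The fallback sets out from 16 and moves the correction of C7 to a stage where the wanted epimer is the thermodynamic one. Compound 16 is taken through the copper hydride/PhMe2SiH and mCPBA sequence to the 7α-configured silyl enol ether F2 and then to the 7-epi ketone F3. In this cis-decalin the 7α-isopropenyl group is axial and syn-axial to C4. A short contact with catalytic DBU in CH2Cl2 should therefore equilibrate C7 through fast α-reprotonation, before conjugation sets in, and the sequence comes back at 20.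

Further compounds
F1 | step 9 | (Z)-configured monocyclic neopentyl iodide (ring A closed, C6H2I, exocyclic dienone) | CC(C)=CC(=O)/C=C1/CC[C@@H](O[Si](C)(C)C(C)(C)C)[C@H](C)[C@@]1(C)CI
F2 | step 10 | 7α-isopropenyl epimer of silyl enol ether 19 | C=C(C)[C@@H]1C[C@@]2(C)[C@H](CC[C@@H](O[Si](C)(C)C(C)(C)C)[C@@H]2C)C=C1O[Si](C)(C)c3ccccc3
F3 | step 10 | 7α-isopropenyl epimer of ketone 20 | C=C(C)[C@@H]1C[C@@]2(C)[C@H](CC[C@@H](O[Si](C)(C)C(C)(C)C)[C@@H]2C)[C@@H](O[Si](C)(C)c3ccccc3)C1=O
F4 | step 11 | 9β-hydroperoxy-3α-(tert-butyldimethylsilyloxy)-7β-isopropenyl-10βH-eremophil-11-en-8-one | C=C(C)[C@H]1C[C@@]2(C)[C@H](CC[C@@H](O[Si](C)(C)C(C)(C)C)[C@@H]2C)[C@@H](OO)C1=O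
F5 | step 11 | 9β-hydroxy-3α-(tert-butyldimethylsilyloxy)-7β-isopropenyl-10βH-eremophil-11-en-8-one | C=C(C)[C@H]1C[C@@]2(C)[C@H](CC[C@@H](O[Si](C)(C)C(C)(C)C)[C@@H]2C)[C@@H](O)C1=O
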